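**Retrosynthetic overview**
1. The dihydropyran is closed last: target ⇐ lactol 30 (loss of water) ⇐ δ-hydroxy aldehyde 29.
2. Key bond C13–C13′: the CH2 of spiro-epoxide 17, normally an electrophile, is converted into a nucleophilic β-lactonyl radical (a homoenolate equivalent of the α-hydroxy lactone) and joined to the electrophilic β-carbon of enal 28; the C11–O bond is already in place.
3. 17 ⇐ cis-fused eudesmanolide 16 ⇐ (S)-carvone (ring B); ring A by conjugate addition/intramolecular alkylation, lactone by Shapiro olefination/iodolactonisation, oxirane last.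
4. 28 ⇐ ent-β-elemene 26 ⇐ acyclic acid 21 (enantioselective Ireland–Claisen sets C10′/C5′; carbonyl-ene closure sets C7′).
5. Ring order: B → A → γ-lactone → oxirane; elemane cyclohexane separately; dihydropyran at the end.

Structure check: the lactone half is cis-fused (H-5 syn to CH3-10, i.e. 5-epi-isoalantolactone) and the elemane half is the antipode of natural β-elemene, so neither natural product can serve and both halves are built de novo.
Assumption: eudesmane numbering (C1–C15, CH3-10 = β) is used for the lactone half and primed elemane numbering for the other half; the (S,S)-boron controller is written and is exchanged for its (R,R)-antipode should the sense of induction prove reversed.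

**Part A – epoxy lactone 17**

Step 1
Reactants: 1 (S)-(+)-carvone
Product: 2 (S)-10-hydroxycarvone
Conditions: SeO2 (0.5 equiv), t-BuOOH (2 equiv), CH2Cl2, rt, 48 h
Reagents that add atoms: selenium dioxide, O=[Se]=O; tert-butyl hydroperoxide, CC(C)(C)OO
Why: Riley allylic oxidation (ene reaction, then [2,3]-shift) attacks only the electron-rich isopropenyl group at its methyl, the enone alkene being deactivated; the carvone stereocentre (future C7) is untouched.

Step 2
Reactants: 3 5-chloropent-1-yne
Product: 5 2-bromo-5-chloropent-1-ene, via alkenylborane 4 (not isolated)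
Conditions: B-bromo-9-BBN, CH2Cl2, 0 °C → rt; then AcOH, 0 °C
Reagents that add atoms: B-bromo-9-borabicyclo[3.3.1]nonane, BrB1C2CCCC1CCC2
Why: syn-bromoboration puts bromine on the internal alkyne carbon and protodeboronation gives the 2-bromo-1-alkene (formal Markovnikov hydrobromination).

Step 3
Reactants: 2 (S)-10-hydroxycarvone; 5 2-bromo-5-chloropent-1-ene
Product: 9 (3S,5S)-3-(5-chloropent-1-en-2-yl)-5-(3-hydroxyprop-1-en-2-yl)-2-methylcyclohexan-1-one (C2 epimers), via alkenylmagnesium bromide 6 (not isolated), via silyl ether 7 (not isolated), via bis-silyl enol ether 8 (not isolated)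
Conditions: (a) 5, Mg, THF, 40 °C; (b) 2, Me3SiCl (2.5 equiv), Et3N, THF, 0 °C; (c) a + b, CuBr·SMe2 (10 mol %), −78 → −30 °C; (d) 1 M HCl, THF, rt
Reagents that add atoms: none
Why: copper-catalysed conjugate addition of the alkenyl Grignard reagent (accelerated by Me3SiCl, hydroxyl masked in situ) occurs by axial attack anti to the side chain of the carvone ring, setting C5 trans to C7.

Step 4
Reactants: 9 chloro ketone
Product: 10 12-hydroxy-5βH-eudesma-4(15),11(13)-dien-9-one (cis-fused; 7αH; 10β-CH3)
Conditions: t-BuOK (2.5 equiv), t-BuOH/THF, 50 °C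
Reagents that add atoms: none
Why: Piers-type methylenecyclohexane annulation: the reversibly formed tetrasubstituted enolate is C-alkylated by the primary chloride (6-exo-tet) on the face that carries the tether, giving the cis ring fusion and the quaternary C10 with CH3 syn to H-5.

Step 5
Reactants: 10 hydroxy ketone
Product: 11 p-toluenesulfonylhydrazone of 10
Conditions: TsNHNH2, PPTS (cat.), EtOH, 70 °C
Reagents that add atoms: p-toluenesulfonyl hydrazide, Cc1ccc(cc1)S(=O)(=O)NN
Why: acid-catalysed condensation gives the hydrazone needed for the Shapiro reaction; no stereocentre is touched.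

Step 6
Reactants: 11 tosylhydrazone
Product: 12 5βH-eudesma-4(15),8,11(13)-trien-12-ol
Conditions: n-BuLi (3.5 equiv), TMEDA, THF, −78 → 0 °C; then H2O
Reagents that add atoms: none
Why: Shapiro reaction: deprotonation is possible only at C8 (C10 is quaternary), loss of sulfinate and N2 gives the alkenyllithium, and protonation leaves the C8=C9 alkene, removing the C9 oxygen.

Step 7
Reactants: 12 trienol
Product: 14 5βH-eudesma-4(15),8,11(13)-trien-12-oic acid, via enal 13 (not isolated)
Conditions: PhI(OAc)2, TEMPO (10 mol %), CH2Cl2, rt; then NaClO2, NaH2PO4, 2-methylbut-2-ene, t-BuOH/H2O, 0 °C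
Reagents that add atoms: sodium chlorite, [Na+].[O-]Cl=O
Why: TEMPO oxidation of the allylic alcohol followed by Pinnick oxidation with an alkene scavenger gives the acrylic acid without touching the other alkenes or C7.

Step 8
Reactants: 14 trienoic acid
Product: 15 9α-iodo-5βH-eudesma-4(15),11(13)-dien-12,8β-olide
Conditions: I2, NaHCO3, MeCN, 0 °C, dark
Reagents that add atoms: iodine, II
Why: iodolactonisation: the carboxylate on C11 can reach only C8 of the reversibly formed C8–C9 iodonium ion (5-exo), on the face of the C7 side chain, so the γ-lactone is cis-fused (anti addition, O-8 β, I-9 α) and C8 is set.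

Step 9
Reactants: 15 iodolactone
Product: 16 5βH-eudesma-4(15),11(13)-dien-12,8β-olide (5-epi-isoalantolactone)
Conditions: Bu3SnH (1.05 equiv, slow addition), AIBN (cat.), PhH, 80 °C
Reagents that add atoms: none
Why: radical dehalogenation: iodine abstraction by the stannyl radical is faster than its reversible addition to the acrylate, and C9 keeps no stereocentre.

Step 10
Reactants: 16 5-epi-isoalantolactone
Product: 17 11α,13-epoxy-5βH-eudesm-4(15)-en-12,8β-olide
Conditions: t-BuOOH, benzyltrimethylammonium hydroxide (cat.), THF, 0 °C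
Reagents that add atoms: tert-butyl hydroperoxide, CC(C)(C)OO
Why: Weitz–Scheffer nucleophilic epoxidation touches only the electron-poor alkene; the enolate closes on the convex face of the cis-fused lactone (the face of H-7 and H-8), setting C11 with oxygen α.

**Part B – ent-β-elemenal 28**

Step 11
Reactants: 18 geraniol; 19 3-methylbut-3-enoic acid
Product: 20 geranyl 3-methylbut-3-enoate
Conditions: DCC, DMAP (cat.), CH2Cl2, 0 °C
Reagents that add atoms: none
Why: Steglich esterification at low temperature keeps the β,γ-alkene out of conjugation.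

Step 12
Reactants: 20 geranyl ester
Product: 21 (2R,3R)-3-ethenyl-3,7-dimethyl-2-(prop-1-en-2-yl)oct-6-enoic acid
Conditions: (S,S)-2-bromo-4,5-diphenyl-1,3-bis[3,5-bis(trifluoromethyl)phenylsulfonyl]-1,3,2-diazaborolidine (made from the bis-sulfonamide and BBr3, CH2Cl2), Et3N, toluene/hexane, −78 → 4 °C, 3 d; aqueous work-up
Reagents that add atoms: none
Why: enantioselective Ireland–Claisen rearrangement: the chiral boron ketene acetal (isopropenyl trans to O–B) rearranges through a chair transition state on the (E)-allyl ester, fixing quaternary C10′ and C5′ with vinyl and isopropenyl in the relative arrangement needed, the controller choosing the face.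

Step 13
Reactants: 21 acid
Product: 22 (2R,3R)-3-ethenyl-3,7-dimethyl-2-(prop-1-en-2-yl)oct-6-en-1-ol
Conditions: LiAlH4, Et2O, 0 °C → rt
Reagents that add atoms: none
Why: hydride reduction of the acid; neither stereocentre can epimerise.

Step 14
Reactants: 22 alcohol
Product: 23 (2R,3R)-3-ethenyl-3,7-dimethyl-2-(prop-1-en-2-yl)oct-6-enal
Conditions: PhI(OAc)2, TEMPO (10 mol %), CH2Cl2, rt
Reagents that add atoms: none
Why: TEMPO oxidation stops at the aldehyde under non-basic conditions, avoiding α-epimerisation or conjugation of the β,γ-alkene.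

Step 15
Reactants: 23 aldehyde
Product: 24 (1R,2R,3R,6R)-3-ethenyl-3-methyl-2,6-di(prop-1-en-2-yl)cyclohexan-1-ol
Conditions: Me2AlCl (1.1 equiv), CH2Cl2, −78 → −40 °C
Reagents that add atoms: none
Why: intramolecular carbonyl-ene cyclisation (citronellal-to-isopulegol type) through a chair transition state with equatorial substituents closes the ring and sets C7′ cis to the C5′ isopropenyl group (the C6′ carbinol is removed next).

Step 16
Reactants: 24 cyclohexanol
Product: 25 O-[(1R,2R,3R,6R)-3-ethenyl-3-methyl-2,6-di(prop-1-en-2-yl)cyclohexyl] S-methyl dithiocarbonate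
Conditions: NaH, imidazole (cat.), THF; CS2; MeI, rt
Reagents that add atoms: carbon disulfide, S=C=S; iodomethane, CI
Why: xanthate formation prepares the radical deoxygenation.

Step 17
Reactants: 25 xanthate
Product: 26 (1R,2R,4S)-1-ethenyl-1-methyl-2,4-di(prop-1-en-2-yl)cyclohexane (ent-β-elemene)
Conditions: Bu3SnH, AIBN (cat.), toluene, 110 °C
Reagents that add atoms: none
Why: Barton–McCombie deoxygenation removes the C6′ oxygen; the secondary radical has no favourable cyclisation mode and the three stereocentres are untouched.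

Step 18
Reactants: 26 ent-β-elemene
Product: 28 2-[(1S,3R,4R)-4-ethenyl-4-methyl-3-(prop-1-en-2-yl)cyclohexyl]prop-2-enal (ent-β-elemenal), via allylic alcohol 27 (not isolated)
Conditions: SeO2 (0.3 equiv), t-BuOOH, CH2Cl2, 0 °C → rt; then MnO2, CH2Cl2, rt
Reagents that add atoms: selenium dioxide, O=[Se]=O; tert-butyl hydroperoxide, CC(C)(C)OO
Why: Riley oxidation prefers the less hindered isopropenyl group on C7′ (the other is flanked by the quaternary carbon, the vinyl group has no allylic hydrogen) and MnO2 completes the oxidation to the enal; the regioisomer is removed by chromatography.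

**Part C – union**

Step 19
Reactants: 17 epoxy lactone; 28 ent-β-elemenal (1.5 equiv)
Product: 30 spiro-lactol (epimer mixture at C11′/C12′), via hydroxy aldehyde 29 (not isolated)
Conditions: cyanocobalamin (C63H88CoN14O14P, 5 mol %), Zn dust, NH4Cl, DMF, blue LEDs, rt
Reagents that add atoms: none
Why: Proposed new method: zinc-reduced cyanocobalamin (monovalent cobalt) opens the spiro-epoxide by SN2 attack at the unhindered C13 methylene, light-induced homolysis of the 2-hydroxyalkyl–cobalt bond gives the C13 radical (the β-carbon of the lactone, so a polarity-reversed homoenolate equivalent), which adds to the β-carbon C13′ of enal 28 in a reductive Giese addition before the α-formyl radical is reduced and protonated and the δ-hydroxy aldehyde closes to the lactol; the closest known chemistry is the cyanocobalamin/zinc conjugate addition of alkyl halides to Michael acceptors and cobalt-mediated opening of epoxides at the less hindered carbon; C11 keeps the configuration from step 10.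

Step 20
Reactants: 30 spiro-lactol
Product: 31 target CNP0353330.1
Conditions: MsCl, Et3N, CH2Cl2, 0 → 40 °C
Reagents that add atoms: none
Why: mesylation of the anomeric hydroxyl and base-induced elimination (glycal-type dehydration) removes the only β-hydrogen (on C11′) to give the cyclic enol ether; the two undefined centres of 30 become sp2 and no other stereocentre is affected.

**Compound list**
1 | (S)-(+)-carvone | C=C(C)[C@@H]1CC(=O)C(C)=CC1 | starting material
2 | (5S)-5-(3-hydroxyprop-1-en-2-yl)-2-methylcyclohex-2-en-1-one | C=C(CO)[C@@H]1CC(=O)C(C)=CC1 | intermediate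
3 | 5-chloropent-1-yne | ClCCCC#C | starting material
4 | B-[(Z)-2-bromo-5-chloropent-1-en-1-yl]-9-borabicyclo[3.3.1]nonane | Br/C(CCCCl)=C\B1C2CCCC1CCC2 | intermediate
5 | 2-bromo-5-chloropent-1-ene | C=C(Br)CCCCl | intermediate
6 | (5-chloropent-1-en-2-yl)magnesium bromide | C=C(CCCCl)[Mg]Br | intermediate
7 | trimethylsilyl ether of 2 | C=C(CO[Si](C)(C)C)[C@@H]1CC(=O)C(C)=CC1 | intermediate
8 | bis-silyl enol ether of 9 | C=C(CO[Si](C)(C)C)[C@@H]1CC(O[Si](C)(C)C)=C(C)[C@@H](C(=C)CCCCl)C1 | intermediate
9 | (3S,5S)-3-(5-chloropent-1-en-2-yl)-5-(3-hydroxyprop-1-en-2-yl)-2-methylcyclohexan-1-one | C=C(CO)[C@@H]1CC(=O)C(C)[C@@H](C(=C)CCCCl)C1 | intermediate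
10 | 12-hydroxy-5βH-eudesma-4(15),11(13)-dien-9-one | C=C(CO)[C@@H]1CC(=O)[C@@]2(C)CCCC(=C)[C@H]2C1 | intermediate
11 | p-toluenesulfonylhydrazone of 10 | C=C(CO)[C@@H]1CC(=NNS(=O)(=O)c3ccc(C)cc3)[C@@]2(C)CCCC(=C)[C@H]2C1 | intermediate
12 | 5βH-eudesma-4(15),8,11(13)-trien-12-ol | C=C(CO)[C@@H]1C=C[C@@]2(C)CCCC(=C)[C@H]2C1 | intermediate
13 | 5βH-eudesma-4(15),8,11(13)-trien-12-al | C=C(C=O)[C@@H]1C=C[C@@]2(C)CCCC(=C)[C@H]2C1 | intermediate
14 | 5βH-eudesma-4(15),8,11(13)-trien-12-oic acid | C=C(C(=O)O)[C@@H]1C=C[C@@]2(C)CCCC(=C)[C@H]2C1 | intermediate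
15 | 9α-iodo-5βH-eudesma-4(15),11(13)-dien-12,8β-olide | C=C1C(=O)O[C@@H]2[C@@H](I)[C@@]3(C)CCCC(=C)[C@H]3C[C@@H]21 | intermediate
16 | 5βH-eudesma-4(15),11(13)-dien-12,8β-olide, (3aR,4aR,8aR,9aR) | C=C1C(=O)O[C@@H]2C[C@@]3(C)CCCC(=C)[C@H]3C[C@@H]21 | intermediate
17 | 11α,13-epoxy-5βH-eudesm-4(15)-en-12,8β-olide | C1O[C@]12C(=O)O[C@@H]3C[C@@]4(C)CCCC(=C)[C@H]4C[C@@H]32 | intermediate
18 | geraniol | CC(C)=CCC/C(C)=C/CO | starting material
19 | 3-methylbut-3-enoic acid | C=C(C)CC(=O)O | starting material
20 | geranyl 3-methylbut-3-enoate | C=C(C)CC(=O)OC/C=C(\C)CCC=C(C)C | intermediate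
21 | (2R,3R)-3-ethenyl-3,7-dimethyl-2-(prop-1-en-2-yl)oct-6-enoic acid | C=C[C@@](C)(CCC=C(C)C)[C@H](C(O)=O)C(C)=C | intermediate
22 | (2R,3R)-3-ethenyl-3,7-dimethyl-2-(prop-1-en-2-yl)oct-6-en-1-ol | C=C[C@@](C)(CCC=C(C)C)[C@H](CO)C(C)=C | intermediate
23 | (2R,3R)-3-ethenyl-3,7-dimethyl-2-(prop-1-en-2-yl)oct-6-enal | C=C[C@@](C)(CCC=C(C)C)[C@H](C=O)C(C)=C | intermediate
24 | (1R,2R,3R,6R)-3-ethenyl-3-methyl-2,6-di(prop-1-en-2-yl)cyclohexan-1-ol | C=C[C@@]1(C)CC[C@H](C(C)=C)[C@@H](O)[C@@H]1C(=C)C | intermediate
25 | S-methyl dithiocarbonate (xanthate) of 24 | C=C[C@@]1(C)CC[C@H](C(C)=C)[C@@H](OC(=S)SC)[C@@H]1C(=C)C | intermediate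
26 | (1R,2R,4S)-1-ethenyl-1-methyl-2,4-di(prop-1-en-2-yl)cyclohexane | C=C[C@@]1(C)CC[C@H](C(C)=C)C[C@@H]1C(=C)C | intermediate
27 | 2-[(1S,3R,4R)-4-ethenyl-4-methyl-3-(prop-1-en-2-yl)cyclohexyl]prop-2-en-1-ol | C=C[C@@]1(C)CC[C@H](C(=C)CO)C[C@@H]1C(=C)C | intermediate
28 | 2-[(1S,3R,4R)-4-ethenyl-4-methyl-3-(prop-1-en-2-yl)cyclohexyl]prop-2-enal | C=C[C@@]1(C)CC[C@H](C(=C)C=O)C[C@@H]1C(=C)C | intermediate
29 | δ-hydroxy aldehyde (11α-hydroxy lactone carrying the C13–C13′ bond) | C=C[C@@]1(C)CC[C@H](C(C=O)CC[C@]2(O)C(=O)O[C@@H]3C[C@@]4(C)CCCC(=C)[C@H]4C[C@@H]32)C[C@@H]1C(=C)C | intermediate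
30 | spiro-lactol (2-hydroxytetrahydropyran form of 29) | C=C[C@@]1(C)CC[C@H](C2C(O)O[C@@]3(CC2)C(=O)O[C@@H]2C[C@@]4(C)CCCC(=C)[C@H]4C[C@@H]23)C[C@@H]1C(=C)C | intermediate
31 | CNP0353330.1 | C=C[C@@]1(C)CC[C@H](C2=CO[C@@]3(CC2)C(=O)O[C@@H]2C[C@@]4(C)CCCC(=C)[C@H]4C[C@@H]23)C[C@@H]1C(=C)C | target

**Totals**
Total step count: 20. Longest linear sequence: 11 steps (steps 1 or 2, then 3–10, 19, 20).

**Three steps most likely to fail**

Step 19. The low-valent cobalt may reduce enal 28 or the 2-hydroxyalkyl–cobalt species may eliminate back to 16. The fallback sets out from 17 and comes back at 30: the epoxide is opened with MgI2 (Et2O, 0 °C) to the iodohydrin 13-iodo-11α-hydroxy-5βH-eudesm-4(15)-en-12,8β-olide F1. Its primary radical, made by iodine abstraction (Bu3SnH, AIBN, slow addition, PhH, 80 °C), is added to 28, so no low-valent cobalt meets the enal; the adduct closes to 30.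

Step 18. The two isopropenyl groups of 26 may not be distinguished well enough by SeO2. The fallback sets out from 26 and comes back at 28: electrophilic ene-chlorination (NaOCl, AcOH, CH2Cl2/H2O, 0 °C), which is more sensitive to the crowding next to the quaternary carbon, gives the allylic chloride (1R,2R,4S)-4-(3-chloroprop-1-en-2-yl)-1-ethenyl-1-methyl-2-(prop-1-en-2-yl)cyclohexane F2, purified from its regioisomer. Kornblum oxidation (DMSO, NaHCO3, 90 °C) then gives 28.

Step 9. Stannyl radicals can add to the α-methylene lactone. The fallback sets out from 15 and comes back at 17 with the order reversed: the electron-poor alkene of 15 is epoxidised first (t-BuOOH, benzyltrimethylammonium hydroxide, THF, 0 °C) to the iodo epoxide 9α-iodo-11α,13-epoxy-5βH-eudesm-4(15)-en-12,8β-olide F3. The iodine is then removed with Bu3SnH/AIBN when no acrylate is left; 16 is bypassed.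

**Further compounds**
F1 | step 19 | 13-iodo-11α-hydroxy-5βH-eudesm-4(15)-en-12,8β-olide | IC[C@]1(O)C(=O)O[C@@H]2C[C@@]3(C)CCCC(=C)[C@H]3C[C@@H]21
F2 | step 18 | (1R,2R,4S)-4-(3-chloroprop-1-en-2-yl)-1-ethenyl-1-methyl-2-(prop-1-en-2-yl)cyclohexane | C=C[C@@]1(C)CC[C@H](C(=C)CCl)C[C@@H]1C(=C)C
F3 | step 9 | 9α-iodo-11α,13-epoxy-5βH-eudesm-4(15)-en-12,8β-olide | C1O[C@]12C(=O)O[C@@H]3[C@@H](I)[C@@]4(C)CCCC(=C)[C@H]4C[C@@H]32
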